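**Plan**
- The target is an achiral depside. Ring A (5-chloro-2,4-dihydroxy-3,6-dimethylbenzoyl) is esterified to O-4 of ring B (CO2Me at C1, OH at C2, Me at C3, acyloxy at C4, H at C5, Me at C6).
- Cuts, in order: the two ring A benzyl ethers, C2–O back to C2–B, ring B at C2–C3 and C1–C6, and last the acyl–O4 ester bond.
- Enabling feature: C3(Me)–C4(O)–C5(H)–C6(Me) of ring B is the diene of 4-hydroxy-3,6-dimethyl-2-pyrone, whose acidic 4-OH is already the depside oxygen. C1–C2 is an alkyne that carries the ester and a boron standing for the C2 hydroxyl.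
- Forward: ring A is bought as its methyl ester, then chlorinated, benzylated, saponified and attached to pyrone O-4. Ring B grows out of the pyrone ring by [4+2] addition of the boryl propiolate and loss of CO2, and oxidation and hydrogenolysis finish the route.
- Stereochemistry: the target has none. The only stereocentres of the route are the bridgeheads of the transient cycloadduct, and they vanish on aromatisation.

Key step: step 6

Assumption: methyl 2,4-dihydroxy-3,6-dimethylbenzoate (the oakmoss odorant) and 4-hydroxy-3,6-dimethyl-2-pyrone are taken as catalogue chemicals; ring B is numbered from the ester-bearing carbon, so pyrone C3–C6 keep their numbers in ring B.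

Step 1
Reactants: 1 methyl 2,4-dihydroxy-3,6-dimethylbenzoate
Product: 2 methyl 5-chloro-2,4-dihydroxy-3,6-dimethylbenzoate
Conditions: SO2Cl2 (1.05 equiv), CH2Cl2, 0 °C to rt
Reagents that add atoms: sulfuryl chloride, O=S(=O)(Cl)Cl
Why: Electrophilic aromatic chlorination: C5 is the only unsubstituted ring carbon and lies ortho to the 4-OH and para to the 2-OH, so one equivalent of SO2Cl2 should stop at the monochloride.

Step 2
Reactants: 2 methyl 5-chloro-2,4-dihydroxy-3,6-dimethylbenzoate
Product: 3 methyl 2,4-bis(benzyloxy)-5-chloro-3,6-dimethylbenzoate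
Conditions: BnBr (2.5 equiv), K2CO3 (3 equiv), DMF, 70 °C
Reagents that add atoms: benzyl bromide, BrCc1ccccc1
Why: Williamson etherification, in which carbonate in warm DMF also alkylates the hydrogen-bonded 2-OH; benzyl ethers are chosen because they tolerate acid chloride formation, 170 °C and perborate and leave under neutral conditions.

Step 3
Reactants: 3 methyl 2,4-bis(benzyloxy)-5-chloro-3,6-dimethylbenzoate
Product: 4 2,4-bis(benzyloxy)-5-chloro-3,6-dimethylbenzoic acid
Conditions: KOH (10 equiv), DMSO/H2O 4:1, 100 °C; then 1 M HCl, 0 °C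
Reagents that add atoms: potassium hydroxide, [K+].[OH-]
Why: Saponification of a di-ortho-substituted benzoate, for which poorly solvated hydroxide in hot aqueous DMSO is the usual remedy; the benzyl ethers and the electron-rich aryl chloride are inert to base.

Step 4
Reactants: 4 2,4-bis(benzyloxy)-5-chloro-3,6-dimethylbenzoic acid; 5 4-hydroxy-3,6-dimethyl-2H-pyran-2-one
Product: 7 3,6-dimethyl-2-oxo-2H-pyran-4-yl 2,4-bis(benzyloxy)-5-chloro-3,6-dimethylbenzoate, via acid chloride 6 (not isolated)
Conditions: (COCl)2 (1.5 equiv), DMF (cat.), CH2Cl2, 0 °C to rt, evaporate; then 5 (1.1 equiv), Et3N (2 equiv), DMAP (0.1 equiv), CH2Cl2, 0 °C to rt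
Reagents that add atoms: oxalyl chloride, ClC(=O)C(=O)Cl (supplies the acyl chlorine of 6 only; nothing of it stays in 7)
Why: Acid chloride formation under chloroiminium catalysis, then base-mediated O-acylation of the vinylogous acid 5 (pKa near 5) at its 4-oxygen; the C3 methyl group blocks the usual DMAP-induced O-to-C3 acyl shift of 4-acyloxypyrones, so the enol ester should persist.

Step 5
Reactants: 8 methyl propiolate; 9 2-isopropoxy-4,4,5,5-tetramethyl-1,3,2-dioxaborolane
Product: 12 methyl 3-(4,4,5,5-tetramethyl-1,3,2-dioxaborolan-2-yl)propiolate, via lithium methyl propiolate 10 (not isolated), via lithium alkynyl(isopropoxy)borate 11 (not isolated)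
Conditions: n-BuLi (1.0 equiv), THF, −90 °C, 20 min; 9 (1.0 equiv), −78 °C, 2 h; HCl in Et2O (1.05 equiv), −78 °C to rt; filtration under Ar, bulb-to-bulb distillation
Reagents that add atoms: n-butyllithium, [Li]CCCC (supplies the lithium of 10 and 11 only; nothing of it stays in 12)
Why: Standard alkynyllithium–borate route to alkynyl pinacolboronates: the acidic alkyne C–H is deprotonated below −78 °C, where a lithiated propiolate is stable, the acetylide adds to the borate to give the ate complex, and one equivalent of anhydrous HCl removes isopropoxide, with no aqueous work-up because the C(sp)–B bond is water-sensitive.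

Step 6
Reactants: 7 3,6-dimethyl-2-oxo-2H-pyran-4-yl 2,4-bis(benzyloxy)-5-chloro-3,6-dimethylbenzoate; 12 methyl 3-(4,4,5,5-tetramethyl-1,3,2-dioxaborolan-2-yl)propiolate
Product: 14 methyl 4-{[2,4-bis(benzyloxy)-5-chloro-3,6-dimethylbenzoyl]oxy}-3,6-dimethyl-2-(4,4,5,5-tetramethyl-1,3,2-dioxaborolan-2-yl)benzoate, via bridged lactone 13 (not isolated)
Conditions: 12 (3 equiv, added in three portions), dry mesitylene, 170 °C, sealed tube, Ar, 36 h
Reagents that add atoms: none
Why: The pyrone diene C3=C4–C5=C6 of 7 adds to the alkyne of 12 in a thermal, normal-demand Diels–Alder reaction that forms the ring B bonds C2–C3 and C1–C6 and gives the 2-oxabicyclo[2.2.2]octadienone 13, which at this temperature expels its lactone bridge (pyrone O1 and the carbonyl carbon) as CO2 by retro-[4+2] and aromatises. The closest known reaction types are the cycloaddition–decarboxylation of 2-pyrones with alkynyl pinacolboronates to aryl boronates and that of 4-oxygenated 6-methyl-2-pyrones with propiolates and acetylenedicarboxylates to benzoates, and here one alkyne carries both substituents. Ring B is closed by an intermolecular [4+2] cycloaddition (four pyrone carbons plus two alkyne carbons, both sigma bonds in one step) and is fixed as a benzene ring by the cycloreversion. No stereocentre is carried forward, since the two bridgeheads of 13 arise as a racemate and become planar on loss of CO2. The step needs regioselectivity, which rests on matched polarity: pyrone C3 is the electron-rich terminus because the ring oxygen (through C6=C5–C4=C3) and the 4-acyloxy oxygen both push towards it, the boron-bearing alkyne carbon beta to the ester should hold the larger LUMO coefficient because the pinacol oxygens damp the acceptor character of boron, and both diene termini carry a methyl group, so sterics add little bias. The di-ortho-substituted ring A ester, the benzyl ethers and the aryl chloride have no thermal pathway at 170 °C, the C3 methyl blocks an acyl shift from O-4 to carbon, and dry conditions guard against protodeboronation of 12 to methyl propiolate, which would lead to the C2–H arene.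

Step 7
Reactants: 14 methyl 4-{[2,4-bis(benzyloxy)-5-chloro-3,6-dimethylbenzoyl]oxy}-3,6-dimethyl-2-(4,4,5,5-tetramethyl-1,3,2-dioxaborolan-2-yl)benzoate
Product: 15 methyl 4-{[2,4-bis(benzyloxy)-5-chloro-3,6-dimethylbenzoyl]oxy}-2-hydroxy-3,6-dimethylbenzoate
Conditions: NaBO3·4H2O (4 equiv), THF/H2O 1:1, rt
Reagents that add atoms: sodium perborate tetrahydrate, [Na+].[O-]OB=O.O.O.O.O
Why: Oxidation of the C–B bond by peroxide addition to boron, 1,2-aryl shift from boron to oxygen and hydrolysis of the aryl borate; the mildly basic perborate medium at rt should leave the doubly ortho-blocked ring A ester and the equally shielded methyl ester untouched.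

Step 8
Reactants: 15 methyl 4-{[2,4-bis(benzyloxy)-5-chloro-3,6-dimethylbenzoyl]oxy}-2-hydroxy-3,6-dimethylbenzoate
Product: 16 methyl 4-[(5-chloro-2,4-dihydroxy-3,6-dimethylbenzoyl)oxy]-2-hydroxy-3,6-dimethylbenzoate (target)
Conditions: H2 (1 atm), 10% Pd/C, EtOAc, rt
Reagents that add atoms: none
Why: Catalytic hydrogenolysis of the two aryl benzyl ethers; in base-free EtOAc at 1 atm, with the reaction stopped after uptake of two equivalents of H2, the flanked, electron-rich C–Cl bond should survive as it does in related chlorinated depsides, and both esters are inert.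

**Compound list**
1 | methyl 2,4-dihydroxy-3,6-dimethylbenzoate | COC(=O)c1c(C)cc(O)c(C)c1O | starting material
2 | methyl 5-chloro-2,4-dihydroxy-3,6-dimethylbenzoate | COC(=O)c1c(C)c(Cl)c(O)c(C)c1O | intermediate
3 | methyl 2,4-bis(benzyloxy)-5-chloro-3,6-dimethylbenzoate | COC(=O)c1c(C)c(Cl)c(OCc2ccccc2)c(C)c1OCc3ccccc3 | intermediate
4 | 2,4-bis(benzyloxy)-5-chloro-3,6-dimethylbenzoic acid | OC(=O)c1c(C)c(Cl)c(OCc2ccccc2)c(C)c1OCc3ccccc3 | intermediate
5 | 4-hydroxy-3,6-dimethyl-2H-pyran-2-one | Cc1cc(O)c(C)c(=O)o1 | starting material
6 | 2,4-bis(benzyloxy)-5-chloro-3,6-dimethylbenzoyl chloride | ClC(=O)c1c(C)c(Cl)c(OCc2ccccc2)c(C)c1OCc3ccccc3 | intermediate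
7 | 3,6-dimethyl-2-oxo-2H-pyran-4-yl 2,4-bis(benzyloxy)-5-chloro-3,6-dimethylbenzoate | Cc1cc(OC(=O)c2c(C)c(Cl)c(OCc3ccccc3)c(C)c2OCc4ccccc4)c(C)c(=O)o1 | intermediate
8 | methyl propiolate | C#CC(=O)OC | starting material
9 | 2-isopropoxy-4,4,5,5-tetramethyl-1,3,2-dioxaborolane | CC(C)OB1OC(C)(C)C(C)(C)O1 | starting material
10 | lithium methyl propiolate (methyl 3-lithiopropiolate) | [Li]C#CC(=O)OC | intermediate
11 | lithium isopropoxy(3-methoxy-3-oxoprop-1-yn-1-yl)(pinacolato)borate | [Li+].COC(=O)C#C[B-]1(OC(C)C)OC(C)(C)C(C)(C)O1 | intermediate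
12 | methyl 3-(4,4,5,5-tetramethyl-1,3,2-dioxaborolan-2-yl)propiolate | COC(=O)C#CB1OC(C)(C)C(C)(C)O1 | intermediate
13 | methyl 8-{[2,4-bis(benzyloxy)-5-chloro-3,6-dimethylbenzoyl]oxy}-1,4-dimethyl-3-oxo-5-(4,4,5,5-tetramethyl-1,3,2-dioxaborolan-2-yl)-2-oxabicyclo[2.2.2]octa-5,7-diene-6-carboxylate (racemic) | CC12OC(=O)C(C)(C(OC(=O)c3c(C)c(Cl)c(OCc4ccccc4)c(C)c3OCc5ccccc5)=C1)C(B6OC(C)(C)C(C)(C)O6)=C2C(=O)OC | intermediate
14 | methyl 4-{[2,4-bis(benzyloxy)-5-chloro-3,6-dimethylbenzoyl]oxy}-3,6-dimethyl-2-(4,4,5,5-tetramethyl-1,3,2-dioxaborolan-2-yl)benzoate | COC(=O)c1c(C)cc(OC(=O)c2c(C)c(Cl)c(OCc3ccccc3)c(C)c2OCc4ccccc4)c(C)c1B5OC(C)(C)C(C)(C)O5 | intermediate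
15 | methyl 4-{[2,4-bis(benzyloxy)-5-chloro-3,6-dimethylbenzoyl]oxy}-2-hydroxy-3,6-dimethylbenzoate | COC(=O)c1c(C)cc(OC(=O)c2c(C)c(Cl)c(OCc3ccccc3)c(C)c2OCc4ccccc4)c(C)c1O | intermediate
16 | methyl 4-[(5-chloro-2,4-dihydroxy-3,6-dimethylbenzoyl)oxy]-2-hydroxy-3,6-dimethylbenzoate | COC(=O)c1c(C)cc(OC(=O)c2c(C)c(Cl)c(O)c(C)c2O)c(C)c1O | target

Total step count: 8. Longest linear sequence: 7 (steps 1, 2, 3, 4, 6, 7, 8).

**Steps most likely to fail**

**Step 6.**
- Risk: both diene termini carry a methyl group, so the cycloaddition may be slow enough that thermal oligomerisation or protodeboronation of the alkyne outruns it. The orientation of addition may also be poorly controlled.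
- Fallback: ring B is taken as a preformed arene instead of being built. The fallback sets out from acid chloride 6 (made from 4 as in step 4) and a second portion of 1.
- Acylation with Et3N and catalytic DMAP in CH2Cl2 should occur only at the 4-OH of 1, because the 2-OH is held in a hydrogen bond to the neighbouring ester carbonyl and is flanked on both sides.
- This classical depside esterification comes back to the route at 15, just before step 8, and makes no compound outside the list (entry F0).

**Step 5.**
- Risk: the lithiated propiolate may decompose before it is trapped. The ate complex may fall apart into its components because the propiolate anion leaves readily. The C–B bond may be lost by protonolysis during the acid quench or the isolation.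
- Fallback: bromine replaces boron as the placeholder on the alkyne, and boron is introduced on the arene.
- Setting out from 8, NBS with catalytic AgNO3 in acetone gives methyl 3-bromopropiolate F1.
- Heated with 7 in xylene (about 140 °C, sealed tube), F1 should add in the same ester-controlled orientation to give the bridged bromo lactone F2. Loss of CO2 then gives methyl 4-{[2,4-bis(benzyloxy)-5-chloro-3,6-dimethylbenzoyl]oxy}-2-bromo-3,6-dimethylbenzoate F3.
- Miyaura borylation (B2pin2, KOAc, PdCl2(dppf), dioxane, 90 °C) comes back to the route at 14. The hindered, electron-rich C–Cl bond of ring A should be inert to these conditions.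

**Step 7.**
- Risk: boron sits between an ester and a methyl group, so peroxide addition and the aryl shift may be slow. On long exposure to alkaline peroxide the aryl ester link or the methyl ester may be cleaved.
- Fallback: the boron species is changed and an acidic, electrophilic oxidant is used.
- Setting out from 14, KHF2 in MeOH/H2O gives the potassium aryltrifluoroborate F4, which is freed from pinacol by evaporation and trituration.
- F4 is then oxidised with KHSO5 (used as the triple salt 2KHSO5·KHSO4·K2SO4) in acetone/H2O at rt. The medium stays below pH 7, so ester cleavage should not compete, and the sequence comes back to the route at 15.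

**Further compounds**
F0 | step 6 | none | none
F1 | step 5 | methyl 3-bromopropiolate | COC(=O)C#CBr
F2 | step 5 | methyl 8-{[2,4-bis(benzyloxy)-5-chloro-3,6-dimethylbenzoyl]oxy}-5-bromo-1,4-dimethyl-3-oxo-2-oxabicyclo[2.2.2]octa-5,7-diene-6-carboxylate (racemic) | CC12OC(=O)C(C)(C(OC(=O)c3c(C)c(Cl)c(OCc4ccccc4)c(C)c3OCc5ccccc5)=C1)C(Br)=C2C(=O)OC
F3 | step 5 | methyl 4-{[2,4-bis(benzyloxy)-5-chloro-3,6-dimethylbenzoyl]oxy}-2-bromo-3,6-dimethylbenzoate | COC(=O)c1c(C)cc(OC(=O)c2c(C)c(Cl)c(OCc3ccccc3)c(C)c2OCc4ccccc4)c(C)c1Br
F4 | step 7 | potassium (3-{[2,4-bis(benzyloxy)-5-chloro-3,6-dimethylbenzoyl]oxy}-6-(methoxycarbonyl)-2,5-dimethylphenyl)trifluoroborate | [K+].COC(=O)c1c(C)cc(OC(=O)c2c(C)c(Cl)c(OCc3ccccc3)c(C)c2OCc4ccccc4)c(C)c1[B-](F)(F)F
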